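**Retrosynthetic overview**

1. Germacrane numbering is used (ring C1–C10, C14 methyl on C10, C15 methyl on C4, isopropyl on C7); the target is the (1(10)E,3R,4R,5R,6S,7R) isomer. The C3 angelate and then the C6 acetate go on last, and the C3 carbinol comes from chelation-controlled reduction of a 4,5-epoxy-3-ketone.
2. Enabling feature: the C4–C5 oxirane lies next to oxygenated C3, and C4 carries the C15 methyl group. With C3 raised to a ketone, the 4,5-epoxy-3-ketone is the retron of a carbonyl-stabilised sulfonium-ylide epoxidation (C4 = ylide carbon, C5 = aldehyde carbon).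
3. Key disconnection: the C4–C5 bond and the C4–O bond in one intramolecular ylide epoxidation of an acyclic keto-sulfonium aldehyde. The ten-membered carbocycle and the oxirane form in the same operation (the only ring-forming step), and C4 and C5 are set under control of C6.
4. The acyclic chain comes from geranyl acetate, which already holds the E-1(10) alkene. An asymmetric glyoxylate-ene reaction at the prenyl terminus makes the C6–C7 bond, both stereocentres and the isopropyl skeleton; a Pd-catalysed allyl–alkenylstannane coupling makes the C2–C3 bond; bromination of the resulting enol ether gives the α-bromo ketone.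

Key step: step 9

Remark: the enol ether geometry in 6–10 and the configuration at the bromine- or sulfur-bearing carbon in 11–13 are not controlled; both are erased later (bromination, ylide formation), so mixtures are carried.

Remark: geranyl acetate, ethyl glyoxylate (freshly distilled from its toluene solution), ethyl prop-1-enyl ether and angelic acid are taken as commercial.

**Route**

Step 1
Reactants: 1 geranyl acetate; 2 ethyl glyoxylate
Product: 3 ethyl (2S,3R,6E)-8-(acetyloxy)-2-hydroxy-6-methyl-3-(prop-1-en-2-yl)oct-6-enoate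
Conditions: (S)-BINOL (10 mol %), TiCl2(OiPr)2 (10 mol %), 4 Å molecular sieves, CH2Cl2, −30 °C
Reagents that add atoms: none
Why: In this chiral-Lewis-acid-catalysed glyoxylate-ene reaction the aldehyde should bond to the less substituted carbon of the electron-rich terminal alkene (the 2,3-alkene is deactivated by the allylic acetate) and take a hydrogen from a terminal methyl group to leave the isopropenyl group; the (S)-BINOL–titanium catalyst is expected to set C2 as S, and the syn-selective transition state precedented for trisubstituted alkenes to set C3 as R.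

Step 2
Reactants: 3 ethyl (2S,3R,6E)-8-(acetyloxy)-2-hydroxy-6-methyl-3-(prop-1-en-2-yl)oct-6-enoate
Product: 4 ethyl (2S,3R,6E)-8-(acetyloxy)-2-hydroxy-6-methyl-3-(propan-2-yl)oct-6-enoate
Conditions: H2 (1 atm), RhCl(PPh3)3 (5 mol %), benzene–EtOH, 25 °C
Reagents that add atoms: none
Why: Homogeneous hydrogenation with RhCl(PPh3)3 should reduce only the unhindered 1,1-disubstituted alkene and leave the trisubstituted alkene and the allylic acetate; no stereocentre is formed or touched.

Step 3
Reactants: 4 ethyl (2S,3R,6E)-8-(acetyloxy)-2-hydroxy-6-methyl-3-(propan-2-yl)oct-6-enoate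
Product: 5 ethyl (2S,3R,6E)-8-(acetyloxy)-6-methyl-3-(propan-2-yl)-2-[(triethylsilyl)oxy]oct-6-enoate
Conditions: Et3SiOTf, 2,6-lutidine, CH2Cl2, −78 → 0 °C
Reagents that add atoms: triethylsilyl trifluoromethanesulfonate, CC[Si](CC)(CC)OS(=O)(=O)C(F)(F)F
Why: Silyl ether formation with the triflate and a hindered base should protect the hindered α-hydroxy ester without epimerisation; the triethylsilyl group is chosen because it can be removed late under buffered fluoride conditions.

Step 4
Reactants: 6 ethyl prop-1-enyl ether (cis/trans mixture)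
Product: 8 tributyl(1-ethoxyprop-1-en-1-yl)stannane, via 1-ethoxyprop-1-enyllithium 7 (not isolated)
Conditions: t-BuLi, THF, −78 → 0 °C; then Bu3SnCl, −78 → 25 °C
Reagents that add atoms: tributyltin chloride, CCCC[Sn](Cl)(CCCC)CCCC
Why: Oxygen-directed α-lithiation of the enol ether followed by stannylation should give the masked acyl-anion reagent; its alkene geometry is immaterial.

Step 5
Reactants: 5 ethyl (2S,3R,6E)-8-(acetyloxy)-6-methyl-3-(propan-2-yl)-2-[(triethylsilyl)oxy]oct-6-enoate; 8 tributyl(1-ethoxyprop-1-en-1-yl)stannane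
Product: 9 ethyl (2S,3R,6E)-9-ethoxy-6-methyl-3-(propan-2-yl)-2-[(triethylsilyl)oxy]undeca-6,9-dienoate
Conditions: Pd2(dba)3 (2.5 mol %), LiCl (3 equiv), DMF, 40 °C
Reagents that add atoms: none
Why: In this Stille-type allyl–alkenyl coupling, zerovalent palladium ionises the allylic acetate to a π-allyl complex and the alkenyl group should be delivered to the primary terminus with retention of the E trisubstituted alkene, while ester and silyl ether are untouched.

Step 6
Reactants: 9 ethyl (2S,3R,6E)-9-ethoxy-6-methyl-3-(propan-2-yl)-2-[(triethylsilyl)oxy]undeca-6,9-dienoate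
Product: 10 (2S,3R,6E)-9-ethoxy-6-methyl-3-(propan-2-yl)-2-[(triethylsilyl)oxy]undeca-6,9-dienal
Conditions: i-Bu2AlH (1.1 equiv), CH2Cl2, −78 °C; aqueous KNaC4H4O6 work-up
Reagents that add atoms: none
Why: Partial ester reduction of an α-silyloxy ester at −78 °C should stop at the aldehyde through the stable aluminium hemiacetal, with the enol ether inert and C2 not epimerised.

Step 7
Reactants: 10 (2S,3R,6E)-9-ethoxy-6-methyl-3-(propan-2-yl)-2-[(triethylsilyl)oxy]undeca-6,9-dienal
Product: 11 (2S,3R,6E)-10-bromo-6-methyl-9-oxo-3-(propan-2-yl)-2-[(triethylsilyl)oxy]undec-6-enal (both C10 epimers)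
Conditions: N-bromosuccinimide (1.0 equiv), NaHCO3, THF–H2O (4:1), −20 → 0 °C
Reagents that add atoms: N-bromosuccinimide, O=C1CCC(=O)N1Br; water, O
Why: Electrophilic bromination of the enol ether and hydrolysis of the bromo-oxocarbenium ion should place the bromine regiospecifically on the future C4, which avoids enolisation toward the more acidic allylic methylene; the enol ether reacts far faster than the trisubstituted alkene.

Step 8
Reactants: 11 (2S,3R,6E)-10-bromo-6-methyl-9-oxo-3-(propan-2-yl)-2-[(triethylsilyl)oxy]undec-6-enal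
Product: 12 1-[(5E,9R,10S)-6-methyl-3,11-dioxo-9-(propan-2-yl)-10-[(triethylsilyl)oxy]undec-5-en-2-yl]thiolan-1-ium tetrafluoroborate
Conditions: tetrahydrothiophene (3 equiv), AgBF4 (1.05 equiv), acetone, 0 → 25 °C, dark
Reagents that add atoms: tetrahydrothiophene, C1CCSC1; silver tetrafluoroborate, [Ag+].F[B-](F)(F)F
Why: Silver-assisted SN2 alkylation of the sulfide by the activated α-bromo ketone should give the sulfonium salt with a non-nucleophilic counter-ion; the aldehyde, silyl ether and alkene do not react.

Step 9
Reactants: 12 1-[(5E,9R,10S)-6-methyl-3,11-dioxo-9-(propan-2-yl)-10-[(triethylsilyl)oxy]undec-5-en-2-yl]thiolan-1-ium tetrafluoroborate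
Product: 15 (1(10)E,4S,5R,6S,7R)-4,5-epoxy-6-[(triethylsilyl)oxy]germacr-1(10)-en-3-one, via sulfonium ylide 13 (not isolated), via oxido sulfonium betaine 14 (not isolated)
Conditions: Cs2CO3 (1.5 equiv), MeCN, 1 mM final concentration, 12 added over 12 h by syringe pump, 0 → 25 °C
Reagents that add atoms: none
Why: Proposed new method: carbonate removes the C4 proton of the keto-sulfonium salt (by far the most acidic C–H, so C2–H, C6–H and C7–H are left alone), the acyl-stabilised ylide 13 adds to the C5 aldehyde to give betaine 14, and the alkoxide displaces tetrahydrothiophene at C4. The closest known reaction type is the intermolecular epoxidation of aldehydes by carbonyl-stabilised sulfonium ylides (Johnson–Corey–Chaykovsky reaction, Darzens-type), which has not been used to close a ten-membered carbocycle. The carbocycle closes by 10-exo-trig addition of C4 to the aldehyde carbon and the oxirane by 3-exo-tet displacement at C4. Betaine formation from a stabilised ylide is reversible, so the outcome is decided in the ring-closing displacement through the anti-periplanar betaine, which should place C3 and C6 trans on the oxirane, the E-type geometry that a ten-membered ring holding the E-1(10) alkene accommodates. The sense at C4 and C5 is controlled by the C6 stereocentre: the C4 methyl group is cis to C6 on the oxirane, so allylic-type 1,3-strain keeps H-6 in the plane, the ring chain through C7 must span the face opposite to the oxirane oxygen, and the silyloxy group therefore ends syn (threo) to the new C5–O bond, which with 6S is the configuration of the target. The step needs chemoselective carbanion formation, ring closure in preference to oligomerisation, and trans and threo selectivity; the sulfonium group, slow addition at high dilution, and the C4-methyl/C6 interplay are meant to secure these.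

Step 10
Reactants: 15 (1(10)E,4S,5R,6S,7R)-4,5-epoxy-6-[(triethylsilyl)oxy]germacr-1(10)-en-3-one
Product: 16 (1(10)E,3R,4R,5R,6S,7R)-4,5-epoxy-6-[(triethylsilyl)oxy]germacr-1(10)-en-3-ol
Conditions: Zn(BH4)2, Et2O, −20 °C
Reagents that add atoms: none
Why: In this chelation-controlled reduction of an α,β-epoxy ketone, zinc should bridge the carbonyl and oxirane oxygens and hydride should enter from the peripheral face that carries the C4 methyl group, giving the erythro (anti) epoxy alcohol, 3R.

Step 11
Reactants: 16 (1(10)E,3R,4R,5R,6S,7R)-4,5-epoxy-6-[(triethylsilyl)oxy]germacr-1(10)-en-3-ol; 17 angelic acid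
Product: 19 (1(10)E,3R,4R,5R,6S,7R)-4,5-epoxy-6-[(triethylsilyl)oxy]germacr-1(10)-en-3-yl (2Z)-2-methylbut-2-enoate, via angelic 2,4,6-trichlorobenzoic anhydride 18 (not isolated)
Conditions: 17, 2,4,6-trichlorobenzoyl chloride, Et3N, toluene, 25 °C; then 16, 75 °C
Reagents that add atoms: none
Why: Yamaguchi-type esterification through the mixed anhydride without a nucleophilic catalyst should acylate the C3 alcohol with retention and avoid isomerisation of the angelate to the tiglate.

Step 12
Reactants: 19 (1(10)E,3R,4R,5R,6S,7R)-4,5-epoxy-6-[(triethylsilyl)oxy]germacr-1(10)-en-3-yl (2Z)-2-methylbut-2-enoate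
Product: 20 (1(10)E,3R,4R,5R,6S,7R)-4,5-epoxy-6-hydroxygermacr-1(10)-en-3-yl (2Z)-2-methylbut-2-enoate
Conditions: Bu4NF, AcOH (1:1), THF, 0 → 25 °C
Reagents that add atoms: none
Why: Fluoride-mediated desilylation buffered with acetic acid should free the C6 alcohol without letting its alkoxide open the neighbouring oxirane (Payne rearrangement) and without acid that could trigger transannular cyclisation.

Step 13
Reactants: 20 (1(10)E,3R,4R,5R,6S,7R)-4,5-epoxy-6-hydroxygermacr-1(10)-en-3-yl (2Z)-2-methylbut-2-enoate
Product: 21 (1(10)E,3R,4R,5R,6S,7R)-6-(acetyloxy)-4,5-epoxygermacr-1(10)-en-3-yl (2Z)-2-methylbut-2-enoate (CNP0180504.5)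
Conditions: Ac2O, Et3N, DMAP (cat.), CH2Cl2, 0 → 25 °C
Reagents that add atoms: acetic anhydride, CC(=O)OC(C)=O
Why: DMAP-catalysed acetylation of the secondary C6 alcohol should complete the target without touching any stereocentre.

**Compound list**

1 | geranyl acetate | CC(=O)OC/C=C(\C)CCC=C(C)C | starting material
2 | ethyl glyoxylate | CCOC(=O)C=O | starting material
3 | ethyl (2S,3R,6E)-8-(acetyloxy)-2-hydroxy-6-methyl-3-(prop-1-en-2-yl)oct-6-enoate | CC(=O)OC/C=C(\C)CC[C@H](C(C)=C)[C@H](O)C(=O)OCC | intermediate
4 | ethyl (2S,3R,6E)-8-(acetyloxy)-2-hydroxy-6-methyl-3-(propan-2-yl)oct-6-enoate | CC(=O)OC/C=C(\C)CC[C@H](C(C)C)[C@H](O)C(=O)OCC | intermediate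
5 | ethyl (2S,3R,6E)-8-(acetyloxy)-6-methyl-3-(propan-2-yl)-2-[(triethylsilyl)oxy]oct-6-enoate | CC(=O)OC/C=C(\C)CC[C@H](C(C)C)[C@H](O[Si](CC)(CC)CC)C(=O)OCC | intermediate
6 | ethyl prop-1-enyl ether (cis/trans mixture) | CCOC=CC | starting material
7 | 1-ethoxyprop-1-enyllithium (not isolated) | CCOC([Li])=CC | intermediate
8 | tributyl(1-ethoxyprop-1-en-1-yl)stannane (geometry not defined) | CCOC(=CC)[Sn](CCCC)(CCCC)CCCC | intermediate
9 | ethyl (2S,3R,6E)-9-ethoxy-6-methyl-3-(propan-2-yl)-2-[(triethylsilyl)oxy]undeca-6,9-dienoate (9,10-geometry not defined) | CCOC(=CC)C/C=C(\C)CC[C@H](C(C)C)[C@H](O[Si](CC)(CC)CC)C(=O)OCC | intermediate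
10 | (2S,3R,6E)-9-ethoxy-6-methyl-3-(propan-2-yl)-2-[(triethylsilyl)oxy]undeca-6,9-dienal (9,10-geometry not defined) | CCOC(=CC)C/C=C(\C)CC[C@H](C(C)C)[C@H](O[Si](CC)(CC)CC)C=O | intermediate
11 | (2S,3R,6E)-10-bromo-6-methyl-9-oxo-3-(propan-2-yl)-2-[(triethylsilyl)oxy]undec-6-enal (both C10 epimers) | CC(Br)C(=O)C/C=C(\C)CC[C@H](C(C)C)[C@H](O[Si](CC)(CC)CC)C=O | intermediate
12 | 1-[(5E,9R,10S)-6-methyl-3,11-dioxo-9-(propan-2-yl)-10-[(triethylsilyl)oxy]undec-5-en-2-yl]thiolan-1-ium tetrafluoroborate (both epimers at the sulfur-bearing carbon) | CC([S+]1CCCC1)C(=O)C/C=C(\C)CC[C@H](C(C)C)[C@H](O[Si](CC)(CC)CC)C=O.F[B-](F)(F)F | intermediate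
13 | sulfonium ylide of 12, carbanion at the sulfur-bearing carbon (not isolated) | C[C-]([S+]1CCCC1)C(=O)C/C=C(\C)CC[C@H](C(C)C)[C@H](O[Si](CC)(CC)CC)C=O | intermediate
14 | betaine: ten-membered 3-ketone with 5-oxido and 4-(thiolan-1-ium-1-yl) groups, C5 configured as in 15 and sulfur anti to the oxido group (not isolated) | O=C1C/C=C(\C)CC[C@H](C(C)C)[C@H](O[Si](CC)(CC)CC)[C@@H]([O-])[C@@]1(C)[S+]2CCCC2 | intermediate
15 | (1(10)E,4S,5R,6S,7R)-4,5-epoxy-6-[(triethylsilyl)oxy]germacr-1(10)-en-3-one | O=C1C/C=C(\C)CC[C@H](C(C)C)[C@H](O[Si](CC)(CC)CC)[C@H]2O[C@@]21C | intermediate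
16 | (1(10)E,3R,4R,5R,6S,7R)-4,5-epoxy-6-[(triethylsilyl)oxy]germacr-1(10)-en-3-ol | O[C@@H]1C/C=C(\C)CC[C@H](C(C)C)[C@H](O[Si](CC)(CC)CC)[C@H]2O[C@@]21C | intermediate
17 | angelic acid, (2Z)-2-methylbut-2-enoic acid | C/C=C(/C)C(O)=O | starting material
18 | angelic 2,4,6-trichlorobenzoic anhydride (not isolated) | C/C=C(/C)C(=O)OC(=O)c1c(Cl)cc(Cl)cc1Cl | intermediate
19 | (1(10)E,3R,4R,5R,6S,7R)-4,5-epoxy-6-[(triethylsilyl)oxy]germacr-1(10)-en-3-yl (2Z)-2-methylbut-2-enoate | C/C=C(/C)C(=O)O[C@@H]1C/C=C(\C)CC[C@H](C(C)C)[C@H](O[Si](CC)(CC)CC)[C@H]2O[C@@]21C | intermediate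
20 | (1(10)E,3R,4R,5R,6S,7R)-4,5-epoxy-6-hydroxygermacr-1(10)-en-3-yl (2Z)-2-methylbut-2-enoate | C/C=C(/C)C(=O)O[C@@H]1C/C=C(\C)CC[C@H](C(C)C)[C@H](O)[C@H]2O[C@@]21C | intermediate
21 | (1(10)E,3R,4R,5R,6S,7R)-6-(acetyloxy)-4,5-epoxygermacr-1(10)-en-3-yl (2Z)-2-methylbut-2-enoate, CNP0180504.5 | C/C=C(/C)C(=O)O[C@@H]1C/C=C(\C)CC[C@H](C(C)C)[C@H](OC(C)=O)[C@H]2O[C@@]21C | target

**Step count**

Total steps: 13. Longest linear sequence: 12 (steps 1–3 and 5–13, from geranyl acetate).

**Steps most likely to fail, with fallbacks**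

Step 9 (Proposed new method). The stabilised ylide may add too slowly to the hindered α-silyloxy aldehyde, so that oligomerisation, β-elimination of the sulfonium group or base-induced epimerisation at C6 take over. The oxirane may also close with poor cis/trans or facial control. The fallback uses known chemistry, sets out from 11 and returns at 15. Compound 11 is heated with PPh3 (toluene, 60 °C) to give the phosphonium bromide F1. Deprotonation (aqueous NaOH, CH2Cl2) gives the acyl-stabilised phosphorane F2. Intramolecular Wittig olefination at high dilution (toluene, 90 °C) closes the ring at C4=C5 to the macrocyclic E-enone F3. Nucleophilic (Weitz–Scheffer-type) epoxidation with LiOOt-Bu (from t-BuOOH and n-BuLi, THF, −20 °C) should then attack the exposed outer face of the enone, the face that carries the C6 silyloxy group because the ring chain covers the other, and give 15.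

Step 1. Discrimination between syn and anti transition states or between the aldehyde faces may be insufficient at this trisubstituted terminal alkene, and the developing cation may be captured by the 2,3-alkene (Prins-type cyclisation). The fallback sets the two stereocentres enzymatically; it sets out from 1 and 2 and returns at 4. The ene reaction is run with an achiral catalyst (racemic BINOL, TiCl2(OiPr)2) to give the stereoisomer mixture of ene adducts F4. Hydrogenation as in step 2 gives the isopropyl hydroxy esters F5. Dess–Martin oxidation gives the α-keto ester F6, whose C3 centre is configurationally labile through the enol. A ketoreductase (NADPH-dependent, glucose/glucose dehydrogenase recycling, pH 8 buffer with DMSO, 30 °C), chosen by screening, should then reduce F6 under dynamic kinetic resolution to the (2S,3R) hydroxy ester 4.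

Step 10. Hydride delivery may occur to the other face of the macrocyclic ketone if the ring conformation overrides the zinc chelate. The fallback turns the wrong epimer into the next intermediate; it sets out from 15 and returns at 19. The reduction then gives the 3S alcohol F7. Mitsunobu esterification of F7 with angelic acid 17 (PPh3, diisopropyl azodicarboxylate, toluene, 0 °C) inverts C3 and installs the angelate in the same operation to give 19.

**Further compounds**

F1 | step 9 | [(5E,9R,10S)-6-methyl-3,11-dioxo-9-(propan-2-yl)-10-[(triethylsilyl)oxy]undec-5-en-2-yl]triphenylphosphonium bromide | CC([P+](c1ccccc1)(c1ccccc1)c1ccccc1)C(=O)C/C=C(\C)CC[C@H](C(C)C)[C@H](O[Si](CC)(CC)CC)C=O.[Br-]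
F2 | step 9 | (2S,3R,6E)-6-methyl-9-oxo-3-(propan-2-yl)-2-[(triethylsilyl)oxy]-10-(triphenyl-λ5-phosphanylidene)undec-6-enal | CC(=P(c1ccccc1)(c1ccccc1)c1ccccc1)C(=O)C/C=C(\C)CC[C@H](C(C)C)[C@H](O[Si](CC)(CC)CC)C=O
F3 | step 9 | (1(10)E,4E,6S,7R)-6-[(triethylsilyl)oxy]germacra-1(10),4-dien-3-one | O=C1C/C=C(\C)CC[C@H](C(C)C)[C@H](O[Si](CC)(CC)CC)/C=C1\C
F4 | step 1 | ethyl (6E)-8-(acetyloxy)-2-hydroxy-6-methyl-3-(prop-1-en-2-yl)oct-6-enoate, mixture of stereoisomers at C2 and C3 | CC(=O)OC/C=C(\C)CCC(C(C)=C)C(O)C(=O)OCC
F5 | step 1 | ethyl (6E)-8-(acetyloxy)-2-hydroxy-6-methyl-3-(propan-2-yl)oct-6-enoate, mixture of stereoisomers at C2 and C3 | CC(=O)OC/C=C(\C)CCC(C(C)C)C(O)C(=O)OCC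
F6 | step 1 | ethyl (6E)-8-(acetyloxy)-6-methyl-2-oxo-3-(propan-2-yl)oct-6-enoate, racemic | CC(=O)OC/C=C(\C)CCC(C(C)C)C(=O)C(=O)OCC
F7 | step 10 | (1(10)E,3S,4R,5R,6S,7R)-4,5-epoxy-6-[(triethylsilyl)oxy]germacr-1(10)-en-3-ol | O[C@H]1C/C=C(\C)CC[C@H](C(C)C)[C@H](O[Si](CC)(CC)CC)[C@H]2O[C@@]21C
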